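Flavan numbering is used. Ring C is cut at C2–C3 and at O1–C8a. O1 and C2 are the carbonyl group of a protected 4-hydroxybenzaldehyde, and C3–C4–C4a–C8a is a 2-(2-fluoroaryl)ethylzinc reagent. In one flask the key step adds this reagent to the aldehyde under a chiral titanium catalyst, which sets C2. The alkoxide then displaces fluoride from C8a, completing a formal asymmetric [4+2] annulation. The step exploits that C8a of ring A lies meta to the C5 and C7 oxygens and ortho to the C8 side chain. That chain is carried as a conjugating diarylalkyne that later becomes the 1,2-diketone. The precursor is an open-chain pentasubstituted fluoroarene.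

Key step: step 7

Remark on the chemistry:
- Ring A is the benzo ring, ring C the pyran ring, ring B the aryl group on C2, and ring D the aryl group of the side chain.
- The stereocentre of the target is C2 and has the S configuration.
- MOM stands for methoxymethyl.
- Compounds 1, 4 and 7 are taken as commercial.
- Zn(CH2SiMe3)2 is a reagent made beforehand from Me3SiCH2MgCl and ZnCl2.

Step 1
Reactants: 1 5-fluorobenzene-1,3-diol
Product: 2 1-fluoro-3,5-bis(methoxymethoxy)benzene
Conditions: NaH, MOMCl, DMF, 0 °C to rt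
Reagents that add atoms: chloromethyl methyl ether, COCCl
Why: Williamson-type O-alkylation of both phenoxides; the MOM acetals should survive bases, organometallic reagents and buffered permanganate, and they can be removed at the end without hydrogenation or strong acid.

Step 2
Reactants: 2 1-fluoro-3,5-bis(methoxymethoxy)benzene
Product: 3 3-fluoro-2,4-diiodo-1,5-bis(methoxymethoxy)benzene
Conditions: NIS (2.1 equiv), MeCN, 0 °C to rt, dark
Reagents that add atoms: N-iodosuccinimide, O=C1CCC(=O)N1I
Why: Electrophilic aromatic iodination; each carbon next to fluorine is para to one acetal oxygen, ortho to the other and flanked by the small fluorine, whereas the carbon between the two OMOM groups is shielded, as in the known 2,6-dihalogenation of 1-substituted 3,5-dialkoxybenzenes.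

Step 3
Reactants: 3 3-fluoro-2,4-diiodo-1,5-bis(methoxymethoxy)benzene; 4 oxirane
Product: 6 2-[2-fluoro-3-iodo-4,6-bis(methoxymethoxy)phenyl]ethan-1-ol, via arylmagnesium chloride 5 (not isolated)
Conditions: i-PrMgCl·LiCl (1.0 equiv), THF, −40 °C; then CuI (10 mol %), 4 (3 equiv), −40 to 0 °C; aq. NH4Cl
Reagents that add atoms: none
Why: Iodine–magnesium exchange should stop after one of the two equivalent iodines because the arylmagnesium is electron-rich, and copper-catalysed epoxide opening installs C4 and C3; the mixture stays at or below 0 °C so that the ortho-fluoro Grignard reagent does not collapse to an aryne.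

Step 4
Reactants: 7 4-(methoxymethoxy)benzaldehyde
Product: 8 1-ethynyl-4-(methoxymethoxy)benzene
Conditions: dimethyl (1-diazo-2-oxopropyl)phosphonate, K2CO3, MeOH, rt
Reagents that add atoms: dimethyl (1-diazo-2-oxopropyl)phosphonate, COP(=O)(OC)C(=[N+]=[N-])C(C)=O
Why: Seyferth–Gilbert homologation with the Ohira–Bestmann reagent turns the non-enolisable aromatic aldehyde into the terminal alkyne under mild base that leaves the MOM ether intact.

Step 5
Reactants: 6 2-[2-fluoro-3-iodo-4,6-bis(methoxymethoxy)phenyl]ethan-1-ol; 8 1-ethynyl-4-(methoxymethoxy)benzene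
Product: 9 2-[2-fluoro-4,6-bis(methoxymethoxy)-3-{[4-(methoxymethoxy)phenyl]ethynyl}phenyl]ethan-1-ol
Conditions: PdCl2(PPh3)2 (3 mol %), CuI (5 mol %), Et3N/THF, degassed, 50 °C
Reagents that add atoms: none
Why: Sonogashira coupling at the only C–I bond; the C–F bond, the free primary alcohol and the acetals are inert, and the alkyne carries both carbons of the later diketone.

Step 6
Reactants: 9 2-[2-fluoro-4,6-bis(methoxymethoxy)-3-{[4-(methoxymethoxy)phenyl]ethynyl}phenyl]ethan-1-ol
Product: 10 3-fluoro-4-(2-iodoethyl)-1,5-bis(methoxymethoxy)-2-{[4-(methoxymethoxy)phenyl]ethynyl}benzene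
Conditions: PPh3, imidazole, I2 (premixed), CH2Cl2, 0 °C
Reagents that add atoms: iodine, [I][I]
Why: Appel-type iodination of a primary alcohol; premixing the phosphine with iodine leaves no free iodine that could trigger iodocyclisation of the ortho-alkoxyaryl alkyne.

Step 7
Reactants: 10 3-fluoro-4-(2-iodoethyl)-1,5-bis(methoxymethoxy)-2-{[4-(methoxymethoxy)phenyl]ethynyl}benzene; 7 4-(methoxymethoxy)benzaldehyde
Product: 15 (2S)-5,7-bis(methoxymethoxy)-2-[4-(methoxymethoxy)phenyl]-8-{[4-(methoxymethoxy)phenyl]ethynyl}chromane, via bis(arylethyl)zinc 11 (not isolated), via mixed diorganozinc 12 (not isolated), via zinc alkoxide 13 (not isolated), via potassium alkoxide 14 (not isolated)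
Conditions: one flask: (a) Et2Zn (3 equiv), CuI (0.5 mol %), minimal THF, 50 °C, then volatiles off in vacuo; (b) Zn(CH2SiMe3)2 (0.5 equiv per 10), Et2O, rt; (c) (1R,2R)-1,2-bis(trifluoromethanesulfonamido)cyclohexane (8 mol %), Ti(OiPr)4 (0.6 equiv), 7 (0.85 equiv), Et2O/toluene, −20 °C; (d) KOt-Bu (5 equiv), DMPU, 65 °C; aq. NH4Cl
Reagents that add atoms: none
Why: Iodine–zinc exchange and alkyl scrambling give 12, whose 2-arylethyl group (Me3SiCH2 is a non-transferable ligand) is passed via titanium to the carbonyl carbon of 7 to form C2–C3, and KOt-Bu then strips the alkoxide from zinc and titanium as 14, which adds to C8a and expels fluoride to form O1–C8a. The closest known reaction types are the Ti(OiPr)4/bis(sulfonamide)-catalysed enantioselective addition of functionalised mixed diorganozincs to aromatic aldehydes and the base-mediated intramolecular SNAr of 3-(2-fluoroaryl)propan-1-olates to chromans, run here without isolation of the carbinol. Ring C closes by a 6-exo-trig addition–elimination at C8a. C2, the only stereocentre, is set by catalyst control: the (1R,2R)-ligand should direct the alkyl group to the Si face of the aldehyde, as it does for simple dialkylzincs and benzaldehyde, which gives S, and the C2–O bond is not touched in the ring closure, so S is retained. The SNAr needs site selectivity and chemoselectivity, secured because fluorine is the only leaving group, both carbons next to C8a are substituted (no aryne), the charge of the adduct falls on C8, C6 and C4a (at C8 it is delocalised into the arylethynyl group) and never on the oxygen-bearing C5 and C7, and the six-membered intramolecular attack should outrun tert-butoxide or isopropoxide. Aldehyde 7 is the limiting component, so that no carbonyl compound is left to racemise 14 by reversible hydride transfer.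

Step 8
Reactants: 15 (2S)-5,7-bis(methoxymethoxy)-2-[4-(methoxymethoxy)phenyl]-8-{[4-(methoxymethoxy)phenyl]ethynyl}chromane
Product: 16 1-{(2S)-5,7-bis(methoxymethoxy)-2-[4-(methoxymethoxy)phenyl]chroman-8-yl}-2-[4-(methoxymethoxy)phenyl]ethane-1,2-dione
Conditions: KMnO4, NaHCO3, MgSO4, acetone/H2O, 0 °C to rt
Reagents that add atoms: potassium permanganate, [K+].[O-][Mn](=O)(=O)=O
Why: Buffered permanganate oxidation of a diarylalkyne to a benzil; attack on the electron-rich triple bond should be faster than attack on ethers or benzylic C–H bonds at neutral pH, the buffer prevents base-induced cleavage of the diketone, and C2 is not involved.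

Step 9
Reactants: 16 1-{(2S)-5,7-bis(methoxymethoxy)-2-[4-(methoxymethoxy)phenyl]chroman-8-yl}-2-[4-(methoxymethoxy)phenyl]ethane-1,2-dione
Product: 18 1-[(2S)-5,7-dihydroxy-2-(4-hydroxyphenyl)chroman-8-yl]-2-(4-hydroxyphenyl)ethane-1,2-dione (CNP0332855.1), via tetrakis(trimethylsilyl) ether 17 (not isolated)
Conditions: TMSOTf (8 equiv), 2,2'-bipyridyl (12 equiv), MeCN, 0 °C to rt; then H2O, rt; work-up at pH 5–6
Reagents that add atoms: none
Why: Silyl triflate/2,2'-bipyridyl cleavage of aromatic MOM ethers passes the methoxymethyl groups to the bipyridyl nitrogen and leaves aryl silyl ethers that water hydrolyses; no strong Brønsted acid that could ionise the benzylic C2–O1 bond is present, and no base that could open ring C through a para-quinone methide, so C2 should stay S.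

Compound list
1 | 5-fluorobenzene-1,3-diol | Oc1cc(O)cc(F)c1 | starting material
2 | 1-fluoro-3,5-bis(methoxymethoxy)benzene | COCOc1cc(F)cc(OCOC)c1 | intermediate
3 | 3-fluoro-2,4-diiodo-1,5-bis(methoxymethoxy)benzene | COCOc1cc(OCOC)c(I)c(F)c1I | intermediate
4 | oxirane (ethylene oxide) | C1CO1 | starting material
5 | [2-fluoro-3-iodo-4,6-bis(methoxymethoxy)phenyl]magnesium chloride (LiCl complex, LiCl not drawn) | COCOc1cc(OCOC)c([Mg]Cl)c(F)c1I | intermediate
6 | 2-[2-fluoro-3-iodo-4,6-bis(methoxymethoxy)phenyl]ethan-1-ol | COCOc1cc(OCOC)c(CCO)c(F)c1I | intermediate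
7 | 4-(methoxymethoxy)benzaldehyde | COCOc1ccc(C=O)cc1 | starting material
8 | 1-ethynyl-4-(methoxymethoxy)benzene | COCOc1ccc(C#C)cc1 | intermediate
9 | 2-[2-fluoro-4,6-bis(methoxymethoxy)-3-{[4-(methoxymethoxy)phenyl]ethynyl}phenyl]ethan-1-ol | COCOc1ccc(cc1)C#Cc1c(F)c(CCO)c(OCOC)cc1OCOC | intermediate
10 | 3-fluoro-4-(2-iodoethyl)-1,5-bis(methoxymethoxy)-2-{[4-(methoxymethoxy)phenyl]ethynyl}benzene | COCOc1ccc(cc1)C#Cc1c(F)c(CCI)c(OCOC)cc1OCOC | intermediate
11 | bis{2-[2-fluoro-4,6-bis(methoxymethoxy)-3-{[4-(methoxymethoxy)phenyl]ethynyl}phenyl]ethyl}zinc | COCOc1ccc(cc1)C#Cc1c(F)c(CC[Zn]CCc2c(F)c(C#Cc3ccc(OCOC)cc3)c(OCOC)cc2OCOC)c(OCOC)cc1OCOC | intermediate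
12 | {2-[2-fluoro-4,6-bis(methoxymethoxy)-3-{[4-(methoxymethoxy)phenyl]ethynyl}phenyl]ethyl}[(trimethylsilyl)methyl]zinc | C[Si](C)(C)C[Zn]CCc1c(F)c(C#Cc2ccc(OCOC)cc2)c(OCOC)cc1OCOC | intermediate
13 | [(trimethylsilyl)methyl]zinc (1S)-3-[2-fluoro-4,6-bis(methoxymethoxy)-3-{[4-(methoxymethoxy)phenyl]ethynyl}phenyl]-1-[4-(methoxymethoxy)phenyl]propan-1-olate | C[Si](C)(C)C[Zn]O[C@H](c1ccc(OCOC)cc1)CCc1c(F)c(C#Cc2ccc(OCOC)cc2)c(OCOC)cc1OCOC | intermediate
14 | potassium (1S)-3-[2-fluoro-4,6-bis(methoxymethoxy)-3-{[4-(methoxymethoxy)phenyl]ethynyl}phenyl]-1-[4-(methoxymethoxy)phenyl]propan-1-olate | [K+].[O-][C@H](c1ccc(OCOC)cc1)CCc1c(F)c(C#Cc2ccc(OCOC)cc2)c(OCOC)cc1OCOC | intermediate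
15 | (2S)-5,7-bis(methoxymethoxy)-2-[4-(methoxymethoxy)phenyl]-8-{[4-(methoxymethoxy)phenyl]ethynyl}chromane | COCOc1ccc(cc1)C#Cc1c(OCOC)cc(OCOC)c2c1O[C@H](c1ccc(OCOC)cc1)CC2 | intermediate
16 | 1-{(2S)-5,7-bis(methoxymethoxy)-2-[4-(methoxymethoxy)phenyl]chroman-8-yl}-2-[4-(methoxymethoxy)phenyl]ethane-1,2-dione | COCOc1ccc(cc1)C(=O)C(=O)c1c(OCOC)cc(OCOC)c2c1O[C@H](c1ccc(OCOC)cc1)CC2 | intermediate
17 | tetrakis(trimethylsilyl) ether of 18, (2S) | C[Si](C)(C)Oc1ccc(cc1)C(=O)C(=O)c1c(O[Si](C)(C)C)cc(O[Si](C)(C)C)c2c1O[C@H](c1ccc(O[Si](C)(C)C)cc1)CC2 | intermediate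
18 | 1-[(2S)-5,7-dihydroxy-2-(4-hydroxyphenyl)chroman-8-yl]-2-(4-hydroxyphenyl)ethane-1,2-dione (CNP0332855.1) | O=C(C(=O)c1c(O)cc(O)c2c1O[C@H](c1ccc(O)cc1)CC2)c1ccc(O)cc1 | target

Total step count: 9. Longest linear sequence: 8 steps (steps 1, 2, 3, 5, 6, 7, 8, 9); step 4 is the side branch.

Steps most likely to fail

Step 7. Three processes may spoil it. The many acetal oxygens of the zinc reagent may compete for titanium and erode facial selectivity. The alkoxide may be released only partly from zinc and titanium, so that ring closure stalls. Slow hydride transfer may erode the configuration at C2. The fallback sets out from 10 and comes back at 15, and it sets C2 by ketone reduction instead of carbonyl addition. Iodine–lithium exchange (t-BuLi, Et2O, −78 °C) gives the organolithium F1. Addition of F1 to 7 gives the racemic carbinol F2, and Dess–Martin periodinane gives the ketone F3. Asymmetric transfer hydrogenation with RuCl(p-cymene)[(S,S)-TsDPEN] in HCO2H/Et3N tolerates the alkyne and should give the (S)-carbinol F4. Isolated F4 is closed as its clean potassium alkoxide (KHMDS, THF/DMPU, 60 °C) to 15.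

Step 9. Silyl Lewis acid held between the C8 carbonyl oxygen and O1 may assist ionisation of the benzylic C2–O1 bond, with loss of configurational purity or opening of ring C. Cleavage of the hindered C7 acetal may also remain incomplete. The fallback sets out from 15 and comes back at 18. It moves the acetal cleavage to a stage without the C8 carbonyl group and ends with a neutral ester cleavage. Treatment with p-TsOH (cat.) in MeOH at 40 °C gives the tetraphenol alkyne F5. F5 is acetylated at once (Ac2O, pyridine, 0 °C) to the tetraacetate alkyne F6, before the ortho-alkynylphenol can cyclise. Buffered KMnO4 gives the tetraacetate diketone F7, and NH4OAc in aqueous MeOH at rt frees 18.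

Step 8. Over-oxidation may occur, either as cleavage of the diketone to carboxylic acids or as attack on the benzylic C2–H and C4–H bonds or on the electron-rich ring A. The fallback sets out from 15 and comes back at 16, and it builds the two carbonyl groups stepwise. Semihydrogenation (H2, Pd/CaCO3 poisoned with Pb(OAc)2, quinoline) gives the (Z)-stilbene F8. Dihydroxylation (OsO4 cat., NMO) gives the diol F9 as a diastereomer mixture whose new centres are erased in the next step. A double Swern oxidation ((COCl)2, DMSO, Et3N, −78 °C) gives 16.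

Further compounds
F1 | step 7 | {2-[2-fluoro-4,6-bis(methoxymethoxy)-3-{[4-(methoxymethoxy)phenyl]ethynyl}phenyl]ethyl}lithium | [Li]CCc1c(F)c(C#Cc2ccc(OCOC)cc2)c(OCOC)cc1OCOC
F2 | step 7 | racemic 3-[2-fluoro-4,6-bis(methoxymethoxy)-3-{[4-(methoxymethoxy)phenyl]ethynyl}phenyl]-1-[4-(methoxymethoxy)phenyl]propan-1-ol | OC(c1ccc(OCOC)cc1)CCc1c(F)c(C#Cc2ccc(OCOC)cc2)c(OCOC)cc1OCOC
F3 | step 7 | 3-[2-fluoro-4,6-bis(methoxymethoxy)-3-{[4-(methoxymethoxy)phenyl]ethynyl}phenyl]-1-[4-(methoxymethoxy)phenyl]propan-1-one | O=C(c1ccc(OCOC)cc1)CCc1c(F)c(C#Cc2ccc(OCOC)cc2)c(OCOC)cc1OCOC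
F4 | step 7 | (1S)-3-[2-fluoro-4,6-bis(methoxymethoxy)-3-{[4-(methoxymethoxy)phenyl]ethynyl}phenyl]-1-[4-(methoxymethoxy)phenyl]propan-1-ol | O[C@H](c1ccc(OCOC)cc1)CCc1c(F)c(C#Cc2ccc(OCOC)cc2)c(OCOC)cc1OCOC
F5 | step 9 | (2S)-2-(4-hydroxyphenyl)-8-[(4-hydroxyphenyl)ethynyl]chromane-5,7-diol | Oc1ccc(cc1)C#Cc1c(O)cc(O)c2c1O[C@H](c1ccc(O)cc1)CC2
F6 | step 9 | tetraacetate of F5, (2S) | CC(=O)Oc1ccc(cc1)C#Cc1c(OC(C)=O)cc(OC(C)=O)c2c1O[C@H](c1ccc(OC(C)=O)cc1)CC2
F7 | step 9 | tetraacetate of 18, (2S) | CC(=O)Oc1ccc(cc1)C(=O)C(=O)c1c(OC(C)=O)cc(OC(C)=O)c2c1O[C@H](c1ccc(OC(C)=O)cc1)CC2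
F8 | step 8 | (2S)-5,7-bis(methoxymethoxy)-2-[4-(methoxymethoxy)phenyl]-8-{(Z)-2-[4-(methoxymethoxy)phenyl]ethenyl}chromane | COCOc1ccc(cc1)/C=C\c1c(OCOC)cc(OCOC)c2c1O[C@H](c1ccc(OCOC)cc1)CC2
F9 | step 8 | 1-{(2S)-5,7-bis(methoxymethoxy)-2-[4-(methoxymethoxy)phenyl]chroman-8-yl}-2-[4-(methoxymethoxy)phenyl]ethane-1,2-diol (carbinol centres unassigned) | COCOc1ccc(cc1)C(O)C(O)c1c(OCOC)cc(OCOC)c2c1O[C@H](c1ccc(OCOC)cc1)CC2
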